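**Strategy.** The lactone is cut at C3–C1′ (enolate alkenylation with an east dienyl iodide) and its ring is traced back, through anti-crotylation, to a west dienal. Everything rests on the butyl-bearing carbon C6 of that decadienyl chain: it carries a CH2OH arm and is allylic to the C4=C5 alkene of the (2E,4E)-diene. A Still–Wittig [2,3]-shift exploits exactly this pattern: in one operation it forms the C6–CH2OH bond, transfers the carbinol chirality from C4 to C6 and moves the alkene into conjugation as the E,E-diene; no ring is closed. Its precursor is the tributylstannylmethyl ether of an (S)-configured (2E,5Z)-bis-allylic alcohol, made in six steps from propargyl alcohol.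

Key step: step 7

Locants used below: west chain C1–C10 of the 2-methyldeca-2,4-diene unit (C6 = butyl carbon); lactone O1, C2 (C=O), C3, C4, C5; east chain C1′–C8′ counted from the lactone.

Assumption: in step 4 the (S,S)-ProPhenol dinuclear zinc catalyst is taken to add the alkynyl group to the Si face of enal 6 (the (R,R)-ligand being taken to attack the Re face); the sense would be checked by Mosher ester analysis, and the antipodal ligand is the only change needed if it is reversed.

**West fragment and lactone**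

Step 1
Reactants: 1 prop-2-yn-1-ol
Product: 3 (E)-3-iodo-2-methylprop-2-en-1-ol, via alkenylalane 2 (not isolated)
Conditions: AlMe3 (3 equiv), Cp2ZrCl2 (0.25 equiv), CH2Cl2, 0 °C → rt; then I2, THF, −30 → 0 °C; aq. work-up
Reagents that add atoms: trimethylaluminium, C[Al](C)C; iodine, II
Why: Zirconium-catalysed carboalumination (Negishi) adds methyl and aluminium syn across the alkyne with aluminium at the terminus, and iodinolysis of the C–Al bond with retention should give the E-iodide only.

Step 2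
Reactants: 3 (E)-3-iodo-2-methylprop-2-en-1-ol
Product: 4 (E)-1-iodo-3-[(4-methoxybenzyl)oxy]-2-methylprop-1-ene
Conditions: NaH, PMBCl, Bu4NI (cat.), THF/DMF, 0 °C → rt
Reagents that add atoms: 4-methoxybenzyl chloride, COc1ccc(CCl)cc1
Why: Williamson etherification of a primary allylic alkoxide; the alkenyl iodide has no hydrogen on C2 and cannot eliminate under NaH.

Step 3
Reactants: 4 (E)-1-iodo-3-[(4-methoxybenzyl)oxy]-2-methylprop-1-ene
Product: 6 (E)-4-[(4-methoxybenzyl)oxy]-3-methylbut-2-enal, via alkenyllithium 5 (not isolated)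
Conditions: t-BuLi (2.1 equiv), Et2O, −78 °C; DMF, −78 → 0 °C; then H2O
Reagents that add atoms: N,N-dimethylformamide, CN(C)C=O
Why: Iodine–lithium exchange on an alkenyl iodide proceeds with retention of the E geometry, and formylation of the alkenyllithium with DMF should give the E-enal once the hemiaminal salt is hydrolysed.

Step 4
Reactants: 6 (E)-4-[(4-methoxybenzyl)oxy]-3-methylbut-2-enal; 7 hex-1-yne
Product: 9 (4R,2E)-1-[(4-methoxybenzyl)oxy]-2-methyldec-2-en-5-yn-4-ol, via hexynyl(methyl)zinc 8 (not isolated)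
Conditions: 7 (3 equiv), Me2Zn (3 equiv), (S,S)-ProPhenol (10 mol%), Ph3P=O (20 mol%), toluene, 0 °C; then 6, 0 °C, 24 h; aq. work-up
Reagents that add atoms: none
Why: Catalytic asymmetric alkynylzinc addition to an aldehyde: the dinuclear zinc–ProPhenol complex binds both the enal and the alkynylzinc and should deliver the alkynyl group to the Si face in a 1,2-addition, setting C4 as R.

Step 5
Reactants: 9 (4R,2E)-1-[(4-methoxybenzyl)oxy]-2-methyldec-2-en-5-yn-4-ol
Product: 10 (4S,2E,5Z)-1-[(4-methoxybenzyl)oxy]-2-methyldeca-2,5-dien-4-ol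
Conditions: H2 (1 atm), Pd/CaCO3 poisoned with Pb(OAc)2, quinoline, EtOAc, rt
Reagents that add atoms: none
Why: Lindlar semi-hydrogenation adds H2 syn to the alkyne and should stop at the Z-alkene, sparing the trisubstituted alkene and the PMB ether; C4 keeps its spatial arrangement and becomes S only because the CIP ranking of its two carbon arms is reversed.

Step 6
Reactants: 10 (4S,2E,5Z)-1-[(4-methoxybenzyl)oxy]-2-methyldeca-2,5-dien-4-ol; 11 tributyl(iodomethyl)stannane
Product: 12 tributyl({[(4S,2E,5Z)-1-[(4-methoxybenzyl)oxy]-2-methyldeca-2,5-dien-4-yl]oxy}methyl)stannane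
Conditions: KH, 18-crown-6 (cat.), THF, 0 °C; then 11, 0 °C → rt
Reagents that add atoms: none
Why: Williamson O-alkylation of the potassium alkoxide by SN2 at the primary CH2–I carbon; no bond at C4 is broken, so C4 stays S.

Step 7
Reactants: 12 tributyl({[(4S,2E,5Z)-1-[(4-methoxybenzyl)oxy]-2-methyldeca-2,5-dien-4-yl]oxy}methyl)stannane
Product: 14 (6R,2E,4E)-6-(hydroxymethyl)-1-[(4-methoxybenzyl)oxy]-2-methyldeca-2,4-diene, via lithiomethyl ether 13 (not isolated)
Conditions: n-BuLi (1.3 equiv), THF, −78 °C, 30 min; then H2O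
Reagents that add atoms: none
Why: Tin–lithium exchange at −78 °C turns the stannylmethyl ether into the unstabilised lithiomethyl ether 13, whose carbanion attacks C6 of the Z-alkene on the face that carries the breaking C4–O bond, through a five-membered envelope transition state. The closest known reaction type is the Still–Wittig [2,3]-rearrangement of Z-allylic stannylmethyl ethers to E-homoallylic alcohols with 1,3-chirality transfer. No ring is closed. The new stereocentre C6 (R) is controlled by the S carbinol carbon C4: allylic 1,3-strain with the cis butyl group puts the carbinol hydrogen inside and the propenyl arm outside, so the suprafacial shift copies the C4 configuration onto C6 and the new C4=C5 alkene is E. The step needs regioselectivity for the disubstituted Z terminus over the methyl-bearing terminus of the other allyl arm, which is secured because attack there would build a quaternary carbon, and [2,3] over [1,2] migration, which is secured by holding the carbanion at −78 °C. The PMB ether and the trisubstituted alkene are inert to n-BuLi at this temperature.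

Step 8
Reactants: 14 (6R,2E,4E)-6-(hydroxymethyl)-1-[(4-methoxybenzyl)oxy]-2-methyldeca-2,4-diene
Product: 15 (6R,2E,4E)-6-[(tert-butyldimethylsilyloxy)methyl]-1-[(4-methoxybenzyl)oxy]-2-methyldeca-2,4-diene
Conditions: TBSCl, imidazole, DMF, 0 °C → rt
Reagents that add atoms: tert-butyldimethylsilyl chloride, CC(C)(C)[Si](C)(C)Cl
Why: Standard imidazole-promoted silylation of an unhindered primary alcohol.

Step 9
Reactants: 15 (6R,2E,4E)-6-[(tert-butyldimethylsilyloxy)methyl]-1-[(4-methoxybenzyl)oxy]-2-methyldeca-2,4-diene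
Product: 16 (6R,2E,4E)-6-[(tert-butyldimethylsilyloxy)methyl]-2-methyldeca-2,4-dien-1-ol
Conditions: DDQ (1.2 equiv), CH2Cl2/pH 7 buffer (10:1), 0 °C
Reagents that add atoms: none
Why: Oxidative PMB cleavage by hydride abstraction from the electron-rich benzylic position and hydrolysis of the oxocarbenium ion; the TBS ether is inert, and any dienol oxidised further by DDQ is already the aldehyde of step 10.

Step 10
Reactants: 16 (6R,2E,4E)-6-[(tert-butyldimethylsilyloxy)methyl]-2-methyldeca-2,4-dien-1-ol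
Product: 17 (6R,2E,4E)-6-[(tert-butyldimethylsilyloxy)methyl]-2-methyldeca-2,4-dienal
Conditions: MnO2 (20 equiv), CH2Cl2, rt
Reagents that add atoms: none
Why: Chemoselective MnO2 oxidation of a dienylic alcohol, which should not isomerise the diene or over-oxidise.

Step 11
Reactants: 17 (6R,2E,4E)-6-[(tert-butyldimethylsilyloxy)methyl]-2-methyldeca-2,4-dienal
Product: 18 (3S,4S,5E,7E,9R)-9-[(tert-butyldimethylsilyloxy)methyl]-3,5-dimethyltrideca-1,5,7-trien-4-ol
Conditions: (E)-but-2-ene, KOt-Bu, n-BuLi, THF, −78 → −45 °C; (−)-Ipc2BOMe, −78 °C; BF3·OEt2; 17, −78 °C; then NaOH, H2O2, rt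
Reagents that add atoms: (E)-but-2-ene, C/C=C/C
Why: Brown crotylation: the (E)-crotylborane made from (+)-α-pinene reacts through a closed chair transition state on the Si face of the aldehyde, which should give the anti adduct with the future lactone C5 (carbinol) and C4 (methyl) both S.

Step 12
Reactants: 18 (3S,4S,5E,7E,9R)-9-[(tert-butyldimethylsilyloxy)methyl]-3,5-dimethyltrideca-1,5,7-trien-4-ol
Product: 20 (3S,4S,5E,7E,9R)-9-[(tert-butyldimethylsilyloxy)methyl]-3,5-dimethyltrideca-5,7-diene-1,4-diol, via B-alkyl-9-BBN 19 (not isolated)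
Conditions: 9-BBN (2.5 equiv), THF, 0 °C → rt; then NaOH, H2O2, 0 °C
Reagents that add atoms: hydrogen peroxide, OO
Why: Anti-Markovnikov hydroboration–oxidation; the bulky 9-BBN should take the monosubstituted vinyl group far faster than the di- and trisubstituted alkenes of the conjugated diene.

Step 13
Reactants: 20 (3S,4S,5E,7E,9R)-9-[(tert-butyldimethylsilyloxy)methyl]-3,5-dimethyltrideca-5,7-diene-1,4-diol
Product: 22 (4S,5S)-5-[(2E,4E,6R)-6-{[(tert-butyldimethylsilyl)oxy]methyl}deca-2,4-dien-2-yl]-4-methyldihydrofuran-2(3H)-one, via lactol 21 (not isolated)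
Conditions: TEMPO (0.2 equiv), PhI(OAc)2 (2.5 equiv), CH2Cl2, rt
Reagents that add atoms: none
Why: Oxoammonium (TEMPO/PhI(OAc)2) oxidation is selective for the unhindered primary alcohol; the aldehyde closes to the five-membered lactol, which should be oxidised to the γ-lactone before the hindered secondary dienylic alcohol reacts, and no stereocentre is touched.

**East fragment**

Step 14
Reactants: 3 (E)-3-iodo-2-methylprop-2-en-1-ol
Product: 23 (E)-3-iodo-2-methylprop-2-enal
Conditions: MnO2 (15 equiv), CH2Cl2, rt; used as a solution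
Reagents that add atoms: none
Why: MnO2 oxidation of an allylic alcohol with retention of the alkene geometry.

Step 15
Reactants: 23 (E)-3-iodo-2-methylprop-2-enal
Product: 24 (2E,4E)-5-iodo-4-methylpenta-2,4-dienal
Conditions: Ph3P=CHCHO (1.1 equiv), toluene, 70 °C
Reagents that add atoms: (triphenylphosphoranylidene)acetaldehyde, O=CC=P(c1ccccc1)(c1ccccc1)c1ccccc1
Why: Wittig reaction with a stabilised formyl ylide gives the E-enal by two-carbon homologation; the product dienal is less electrophilic than 23, which should limit a second homologation.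

Step 16
Reactants: 25 (R)-4-benzyl-3-propionyloxazolidin-2-one; 24 (2E,4E)-5-iodo-4-methylpenta-2,4-dienal
Product: 27 (R)-4-benzyl-3-[(2R,3S,4E,6E)-3-hydroxy-7-iodo-2,6-dimethylhepta-4,6-dienoyl]oxazolidin-2-one, via boron enolate 26 (not isolated)
Conditions: Bu2BOTf, Et3N, CH2Cl2, −78 → 0 °C; 24, −78 → 0 °C; pH 7 buffer, MeOH, H2O2
Reagents that add atoms: none
Why: Evans syn-aldol: the Z-boron enolate reacts through a chair Zimmerman–Traxler transition state in which the benzyl group of the auxiliary shields one enolate face, which should give the syn adduct with C2 R and C3 S (C6′ and C5′ of the target).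

Step 17
Reactants: 27 (R)-4-benzyl-3-[(2R,3S,4E,6E)-3-hydroxy-7-iodo-2,6-dimethylhepta-4,6-dienoyl]oxazolidin-2-one
Product: 28 (2R,3S,4E,6E)-3-hydroxy-7-iodo-N-methoxy-N,2,6-trimethylhepta-4,6-dienamide
Conditions: MeNH(OMe)·HCl, AlMe3, CH2Cl2, −10 → 0 °C
Reagents that add atoms: N,O-dimethylhydroxylamine hydrochloride, CNOC.Cl
Why: Aluminium amide transamination of the imide, assisted by the free β-hydroxyl as its aluminium alkoxide, should give the Weinreb amide without epimerisation or retro-aldol and release the auxiliary.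

Step 18
Reactants: 28 (2R,3S,4E,6E)-3-hydroxy-7-iodo-N-methoxy-N,2,6-trimethylhepta-4,6-dienamide
Product: 29 (2R,3S,4E,6E)-7-iodo-N-methoxy-N,2,6-trimethyl-3-(triethylsilyloxy)hepta-4,6-dienamide
Conditions: TESCl, imidazole, DMF, 0 °C → rt
Reagents that add atoms: chlorotriethylsilane, CC[Si](CC)(CC)Cl
Why: Standard silylation of a secondary alcohol, which blocks retro-aldol and proton transfer in the next two steps.

Step 19
Reactants: 29 (2R,3S,4E,6E)-7-iodo-N-methoxy-N,2,6-trimethyl-3-(triethylsilyloxy)hepta-4,6-dienamide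
Product: 30 (3R,4S,5E,7E)-8-iodo-3,7-dimethyl-4-(triethylsilyloxy)octa-5,7-dien-2-one
Conditions: MeMgBr (2 equiv), THF, 0 °C; then H2O
Reagents that add atoms: methylmagnesium bromide, C[Mg]Br
Why: Weinreb ketone synthesis: the chelated tetrahedral magnesium adduct survives until work-up, so only one methyl adds and the α-stereocentre and the alkenyl iodide are untouched.

**Union and deprotection**

Step 20
Reactants: 22 (4S,5S)-5-[(2E,4E,6R)-6-{[(tert-butyldimethylsilyl)oxy]methyl}deca-2,4-dien-2-yl]-4-methyldihydrofuran-2(3H)-one; 30 (3R,4S,5E,7E)-8-iodo-3,7-dimethyl-4-(triethylsilyloxy)octa-5,7-dien-2-one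
Product: 33 (3S,4S,5S)-5-[(2E,4E,6R)-6-{[(tert-butyldimethylsilyl)oxy]methyl}deca-2,4-dien-2-yl]-3-[(1E,3E,5S,6R)-2,6-dimethyl-7-oxo-5-(triethylsilyloxy)octa-1,3-dien-1-yl]-4-methyldihydrofuran-2(3H)-one, via lithium enolate 31 (not isolated), via zinc enolate 32 (not isolated)
Conditions: LiN(SiMe3)2 (1.05 equiv), THF, −78 °C; ZnCl2 (1.5 equiv), −78 °C → rt; 30, Pd2(dba)3 (2.5 mol%), P(t-Bu)3 (5 mol%), THF, rt
Reagents that add atoms: none
Why: Negishi-type palladium-catalysed α-alkenylation of a zinc ester enolate (oxidative addition of the alkenyl iodide with retention, transmetalation, reductive elimination), in which the alkenyl group should enter anti to the C4 methyl to set C3 as S in the all-trans lactone, while the weakly basic zinc enolate spares the methyl ketone and the silyl ethers.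

Step 21
Reactants: 33 (3S,4S,5S)-5-[(2E,4E,6R)-6-{[(tert-butyldimethylsilyl)oxy]methyl}deca-2,4-dien-2-yl]-3-[(1E,3E,5S,6R)-2,6-dimethyl-7-oxo-5-(triethylsilyloxy)octa-1,3-dien-1-yl]-4-methyldihydrofuran-2(3H)-one
Product: 34 (3S,4S,5S)-5-[(2E,4E,6R)-6-(hydroxymethyl)deca-2,4-dien-2-yl]-3-[(1E,3E,5S,6R)-5-hydroxy-2,6-dimethyl-7-oxoocta-1,3-dien-1-yl]-4-methyldihydrofuran-2(3H)-one
Conditions: HF·pyridine, pyridine, THF, 0 °C → rt
Reagents that add atoms: none
Why: Fluoride-assisted cleavage of both silyl ethers under buffered, weakly acidic conditions, which should spare the β-hydroxy ketone (no retro-aldol or elimination), the lactone and the epimerisable C3 and C6′ centres.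

**Compound list**

1 | prop-2-yn-1-ol | C#CCO | starting material
2 | dimethyl[(E)-3-(dimethylalumanyloxy)-2-methylprop-1-enyl]alumane | C[Al](C)OC/C(C)=C/[Al](C)C | intermediate (not isolated)
3 | (E)-3-iodo-2-methylprop-2-en-1-ol | OC/C(C)=C/I | intermediate
4 | (E)-1-iodo-3-[(4-methoxybenzyl)oxy]-2-methylprop-1-ene | COc1ccc(COC/C(C)=C/I)cc1 | intermediate
5 | [(E)-3-[(4-methoxybenzyl)oxy]-2-methylprop-1-enyl]lithium | COc1ccc(COC/C(C)=C/[Li])cc1 | intermediate (not isolated)
6 | (E)-4-[(4-methoxybenzyl)oxy]-3-methylbut-2-enal | COc1ccc(COC/C(C)=C/C=O)cc1 | intermediate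
7 | hex-1-yne | CCCCC#C | starting material
8 | hex-1-ynyl(methyl)zinc | CCCCC#C[Zn]C | intermediate (not isolated)
9 | (4R,2E)-1-[(4-methoxybenzyl)oxy]-2-methyldec-2-en-5-yn-4-ol | CCCCC#C[C@H](O)/C=C(\C)COCc1ccc(OC)cc1 | intermediate
10 | (4S,2E,5Z)-1-[(4-methoxybenzyl)oxy]-2-methyldeca-2,5-dien-4-ol | CCCC/C=C\[C@H](O)/C=C(\C)COCc1ccc(OC)cc1 | intermediate
11 | tributyl(iodomethyl)stannane | CCCC[Sn](CCCC)(CCCC)CI | starting material
12 | tributyl({[(4S,2E,5Z)-1-[(4-methoxybenzyl)oxy]-2-methyldeca-2,5-dien-4-yl]oxy}methyl)stannane | CCCC/C=C\[C@H](OC[Sn](CCCC)(CCCC)CCCC)/C=C(\C)COCc1ccc(OC)cc1 | intermediate (key-step precursor)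
13 | ({[(4S,2E,5Z)-1-[(4-methoxybenzyl)oxy]-2-methyldeca-2,5-dien-4-yl]oxy}methyl)lithium | CCCC/C=C\[C@H](OC[Li])/C=C(\C)COCc1ccc(OC)cc1 | intermediate (not isolated)
14 | (6R,2E,4E)-6-(hydroxymethyl)-1-[(4-methoxybenzyl)oxy]-2-methyldeca-2,4-diene | CCCC[C@H](/C=C/C=C(\C)COCc1ccc(OC)cc1)CO | intermediate (key-step product)
15 | (6R,2E,4E)-6-[(tert-butyldimethylsilyloxy)methyl]-1-[(4-methoxybenzyl)oxy]-2-methyldeca-2,4-diene | CCCC[C@H](/C=C/C=C(\C)COCc1ccc(OC)cc1)CO[Si](C)(C)C(C)(C)C | intermediate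
16 | (6R,2E,4E)-6-[(tert-butyldimethylsilyloxy)methyl]-2-methyldeca-2,4-dien-1-ol | CCCC[C@H](/C=C/C=C(\C)CO)CO[Si](C)(C)C(C)(C)C | intermediate
17 | (6R,2E,4E)-6-[(tert-butyldimethylsilyloxy)methyl]-2-methyldeca-2,4-dienal | CCCC[C@H](/C=C/C=C(\C)C=O)CO[Si](C)(C)C(C)(C)C | intermediate
18 | (3S,4S,5E,7E,9R)-9-[(tert-butyldimethylsilyloxy)methyl]-3,5-dimethyltrideca-1,5,7-trien-4-ol | CCCC[C@H](/C=C/C=C(\C)[C@@H](O)[C@@H](C)C=C)CO[Si](C)(C)C(C)(C)C | intermediate
19 | 9-[(3S,4S,5E,7E,9R)-9-[(tert-butyldimethylsilyloxy)methyl]-4-hydroxy-3,5-dimethyltrideca-5,7-dien-1-yl]-9-borabicyclo[3.3.1]nonane | CCCC[C@H](/C=C/C=C(\C)[C@@H](O)[C@@H](C)CCB1C2CCCC1CCC2)CO[Si](C)(C)C(C)(C)C | intermediate (not isolated)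
20 | (3S,4S,5E,7E,9R)-9-[(tert-butyldimethylsilyloxy)methyl]-3,5-dimethyltrideca-5,7-diene-1,4-diol | CCCC[C@H](/C=C/C=C(\C)[C@@H](O)[C@@H](C)CCO)CO[Si](C)(C)C(C)(C)C | intermediate
21 | (4S,5S)-5-[(2E,4E,6R)-6-{[(tert-butyldimethylsilyl)oxy]methyl}deca-2,4-dien-2-yl]-4-methyltetrahydrofuran-2-ol (both anomers) | CCCC[C@H](/C=C/C=C(\C)[C@H]1OC(O)C[C@@H]1C)CO[Si](C)(C)C(C)(C)C | intermediate (not isolated)
22 | (4S,5S)-5-[(2E,4E,6R)-6-{[(tert-butyldimethylsilyl)oxy]methyl}deca-2,4-dien-2-yl]-4-methyldihydrofuran-2(3H)-one | CCCC[C@H](/C=C/C=C(\C)[C@H]1OC(=O)C[C@@H]1C)CO[Si](C)(C)C(C)(C)C | intermediate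
23 | (E)-3-iodo-2-methylprop-2-enal | O=C/C(C)=C/I | intermediate
24 | (2E,4E)-5-iodo-4-methylpenta-2,4-dienal | O=C/C=C/C(C)=C/I | intermediate
25 | (R)-4-benzyl-3-propionyloxazolidin-2-one | CCC(=O)N1C(=O)OC[C@H]1Cc1ccccc1 | starting material
26 | (Z)-dibutylboron enolate of 25 | C/C=C(\OB(CCCC)CCCC)N1C(=O)OC[C@H]1Cc1ccccc1 | intermediate (not isolated)
27 | (R)-4-benzyl-3-[(2R,3S,4E,6E)-3-hydroxy-7-iodo-2,6-dimethylhepta-4,6-dienoyl]oxazolidin-2-one | I/C=C(C)/C=C/[C@H](O)[C@@H](C)C(=O)N1C(=O)OC[C@H]1Cc1ccccc1 | intermediate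
28 | (2R,3S,4E,6E)-3-hydroxy-7-iodo-N-methoxy-N,2,6-trimethylhepta-4,6-dienamide | I/C=C(C)/C=C/[C@H](O)[C@@H](C)C(=O)N(C)OC | intermediate
29 | (2R,3S,4E,6E)-7-iodo-N-methoxy-N,2,6-trimethyl-3-(triethylsilyloxy)hepta-4,6-dienamide | I/C=C(C)/C=C/[C@H](O[Si](CC)(CC)CC)[C@@H](C)C(=O)N(C)OC | intermediate
30 | (3R,4S,5E,7E)-8-iodo-3,7-dimethyl-4-(triethylsilyloxy)octa-5,7-dien-2-one | I/C=C(C)/C=C/[C@H](O[Si](CC)(CC)CC)[C@@H](C)C(C)=O | intermediate
31 | lithium enolate of 22 | CCCC[C@H](/C=C/C=C(\C)[C@H]1OC(O[Li])=C[C@@H]1C)CO[Si](C)(C)C(C)(C)C | intermediate (not isolated)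
32 | chlorozinc enolate of 22 | CCCC[C@H](/C=C/C=C(\C)[C@H]1OC(O[Zn]Cl)=C[C@@H]1C)CO[Si](C)(C)C(C)(C)C | intermediate (not isolated)
33 | (3S,4S,5S)-5-[(2E,4E,6R)-6-{[(tert-butyldimethylsilyl)oxy]methyl}deca-2,4-dien-2-yl]-3-[(1E,3E,5S,6R)-2,6-dimethyl-7-oxo-5-(triethylsilyloxy)octa-1,3-dien-1-yl]-4-methyldihydrofuran-2(3H)-one | CCCC[C@H](/C=C/C=C(\C)[C@H]1OC(=O)[C@@H](/C=C(C)/C=C/[C@H](O[Si](CC)(CC)CC)[C@@H](C)C(C)=O)[C@@H]1C)CO[Si](C)(C)C(C)(C)C | intermediate
34 | (3S,4S,5S)-5-[(2E,4E,6R)-6-(hydroxymethyl)deca-2,4-dien-2-yl]-3-[(1E,3E,5S,6R)-5-hydroxy-2,6-dimethyl-7-oxoocta-1,3-dien-1-yl]-4-methyldihydrofuran-2(3H)-one | CCCC[C@H](/C=C/C=C(\C)[C@H]1OC(=O)[C@@H](/C=C(C)/C=C/[C@H](O)[C@@H](C)C(C)=O)[C@@H]1C)CO | target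

**Step count.** Total: 21 steps. Longest linear sequence: 15 steps (steps 1–13, 20 and 21, from prop-2-yn-1-ol); the east branch is steps 14–19.

**Steps most likely to fail**

Step 7. Process at risk: homolytic [1,2]-migration through a bis-allylic radical pair and [2,3]-shift into the other allyl arm, both of which divert material from the 1,3-transposed alcohol. Fallback: a copper-mediated, carbamate-directed syn-SN2′ substitution with a hydroxymethyl anion equivalent replaces the sigmatropic shift. It sets out from 10: phenyl isocyanate (DMAP, CH2Cl2) gives the N-phenylcarbamate F1; deprotonation (MeLi, THF, −78 °C), CuI·2LiCl and (i-PrO)Me2SiCH2MgCl should transfer the silylmethyl group to C6 on the face of the carbamate, through the same hydrogen-inside conformer and hence with the same E-alkene and R centre, to give the (isopropoxy)dimethylsilane F2; Tamao oxidation (H2O2, KF, KHCO3, THF/MeOH) turns C–Si into C–OH and comes back to the route at 14.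

Step 20. Process at risk: proton transfer from the more acidic α-alkenyl lactone to unreacted enolate, leading to epimerisation at C3, drift of the C1′=C2′ alkene into conjugation with the lactone or a second alkenylation. Fallback: the polarity of the union is reversed so that no enolate base is present. It sets out from 22 and 30: 22 is converted (LiN(SiMe3)2, Me3SiCl, THF, −78 °C) into the silyl ketene acetal F3 and brominated (NBS, THF, −78 °C) to the α-bromo lactone F4; 30 is stannylated (Me3SnSnMe3, Pd(PPh3)4, toluene, 80 °C) to the dienylstannane F5; Stille coupling of F4 with F5 (Pd2(dba)3, P(2-furyl)3, THF, 50 °C) should pass through the same palladium enolate under neutral conditions and comes back to the route at 33.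

Step 4. Process at risk: poor or reversed facial selectivity in the alkynyl transfer, which would lower the enantiomeric purity of every later west intermediate. Fallback: reagent-controlled reduction of a ketone replaces catalytic C–C bond formation. It sets out from 6 and 7: 7 is lithiated (n-BuLi, THF, −78 °C) to hex-1-ynyllithium F6, which adds to 6 to give the racemic alcohol F7; MnO2 (CH2Cl2) gives the ynone F8; asymmetric transfer hydrogenation with RuCl[(R,R)-TsDPEN](p-cymene) (divalent ruthenium) in i-PrOH, the alkyne taking the site normally occupied by an aryl group, should give the R alcohol and comes back to the route at 9.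

**Further compounds**

F1 | step 7 | (4S,2E,5Z)-1-[(4-methoxybenzyl)oxy]-2-methyldeca-2,5-dien-4-yl N-phenylcarbamate | CCCC/C=C\[C@H](OC(=O)Nc1ccccc1)/C=C(\C)COCc1ccc(OC)cc1
F2 | step 7 | [(2R,3E,5E)-2-butyl-7-[(4-methoxybenzyl)oxy]-6-methylhepta-3,5-dien-1-yl](isopropoxy)dimethylsilane | CCCC[C@H](/C=C/C=C(\C)COCc1ccc(OC)cc1)C[Si](C)(C)OC(C)C
F3 | step 20 | trimethylsilyl ketene acetal of 22 | CCCC[C@H](/C=C/C=C(\C)[C@H]1OC(O[Si](C)(C)C)=C[C@@H]1C)CO[Si](C)(C)C(C)(C)C
F4 | step 20 | (4R,5S)-3-bromo-5-[(2E,4E,6R)-6-{[(tert-butyldimethylsilyl)oxy]methyl}deca-2,4-dien-2-yl]-4-methyldihydrofuran-2(3H)-one (C3 epimers) | CCCC[C@H](/C=C/C=C(\C)[C@H]1OC(=O)C(Br)[C@@H]1C)CO[Si](C)(C)C(C)(C)C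
F5 | step 20 | (3R,4S,5E,7E)-3,7-dimethyl-4-(triethylsilyloxy)-8-(trimethylstannyl)octa-5,7-dien-2-one | C[Sn](C)(C)/C=C(C)/C=C/[C@H](O[Si](CC)(CC)CC)[C@@H](C)C(C)=O
F6 | step 4 | hex-1-ynyllithium | CCCCC#C[Li]
F7 | step 4 | racemic (E)-1-[(4-methoxybenzyl)oxy]-2-methyldec-2-en-5-yn-4-ol | CCCCC#CC(O)/C=C(\C)COCc1ccc(OC)cc1
F8 | step 4 | (E)-1-[(4-methoxybenzyl)oxy]-2-methyldec-2-en-5-yn-4-one | CCCCC#CC(=O)/C=C(\C)COCc1ccc(OC)cc1
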